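**Retrosynthetic overview**
1. Last disconnection: fluoride unmasks all four phenols of the target at once from silicon (two triisopropylsilyl (TIPS) ethers and one Si(tBu)2 bridge).
2. Key disconnection: the biaryl bond flavone C6–coumarin C8. It is closed by a palladium-catalysed intramolecular C–H arylation across a temporary O5–Si(tBu)2–O7 bridge, a position-controlled counterpart of the oxidative phenol coupling of apigenin and umbelliferone presumed in the biosynthesis.
3. Enabling feature: each carbon of this bond has a phenolic oxygen as neighbour. O5 on flavone ring A has only one free ortho carbon, C6 (the other is the ring-fusion atom C4a); O7 on the coumarin benzo ring lies next to C8. The 5-OH, chelated to the C4 carbonyl of ring C, is also the one hydroxyl of apigenin that stays free on silylation.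
4. Fragments: 7,4'-bis-O-TIPS-apigenin (one step from apigenin) and 7-hydroxy-8-iodocoumarin (one step from umbelliferone).
5. Ring order: flavone rings A, B, C and both coumarin rings come with the starting materials. The only ring formed is the temporary seven-membered dioxasilepine (step 4), which is opened again in step 5.

Key step: step 4

Assumption: the SMILES defines no configuration for the tetra-ortho-oxygenated biaryl axis, so the axis is treated as stereochemically undefined and is formed without control (racemic if it is configurationally stable).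
Notation: flavone atoms are numbered as in apigenin (ring B primed); coumarin atoms are written as "coumarin C8", "coumarin O7" and so on.

**Step 1**
Reactants: 1 apigenin
Product: 2 7,4'-bis-O-(triisopropylsilyl)apigenin (5-OH free)
Conditions: TIPSCl (2.2 equiv), imidazole (5 equiv), DMF, 0 °C → rt
Reagents that add atoms: chlorotriisopropylsilane (TIPSCl), CC(C)[Si](Cl)(C(C)C)C(C)C
Why: Chemoselective O-silylation of phenols (chlorosilane–imidazole method): the acidic, unhindered 7-OH and 4'-OH are silylated, while the 5-OH, held in a hydrogen bond to the C4 carbonyl and peri-hindered, should not react with the bulky chlorosilane.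

**Step 2**
Reactants: 3 umbelliferone (7-hydroxycoumarin)
Product: 4 7-hydroxy-8-iodocoumarin
Conditions: I2 (1.0 equiv), KI, 20% aq NH3, 0 °C → rt; acidic work-up
Reagents that add atoms: iodine, II
Why: Electrophilic aromatic iodination of the phenoxide: in the umbelliferone anion C8, ortho to O7 and flanked by the ring oxygen, is the most nucleophilic carbon (the site of its Mannich, Duff and Claisen chemistry), so one equivalent of iodine should give the 8-iodide.

**Step 3**
Reactants: 2 7,4'-bis-O-(triisopropylsilyl)apigenin; 4 7-hydroxy-8-iodocoumarin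
Product: 6 di-tert-butyl[7,4'-bis-O-TIPS-apigenin-5-yloxy](8-iodo-2-oxo-2H-chromen-7-yloxy)silane, via flavon-5-yloxysilyl triflate 5 (not isolated)
Conditions: 2, tBu2Si(OTf)2 (1.05 equiv), Et3N (4 equiv), CH2Cl2, −78 → 0 °C; then 4 (1.1 equiv), DMAP (0.2 equiv), 0 → 40 °C
Reagents that add atoms: di-tert-butylsilyl bis(trifluoromethanesulfonate), CC(C)(C)[Si](OS(=O)(=O)C(F)(F)F)(OS(=O)(=O)C(F)(F)F)C(C)(C)C
Why: Two successive nucleophilic substitutions at silicon (synthesis of an unsymmetrical bis(aryloxy)silane): the highly electrophilic bis-triflate should silylate even the chelated 5-OH, the crowded mono-triflate 5 cannot take up a second flavone, and DMAP catalysis then lets the smaller, more acidic phenol 4 displace the remaining triflate.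

**Step 4**
Reactants: 6 di-tert-butyl[7,4'-bis-O-TIPS-apigenin-5-yloxy](8-iodo-2-oxo-2H-chromen-7-yloxy)silane
Product: 7 di-tert-butylsilylene-bridged 6-(coumarin-8-yl)flavone (flavone C6 bonded to coumarin C8; flavone O5 and coumarin O7 held by one Si(tBu)2 in a seven-membered 1,3,2-dioxasilepine; 7-O- and 4'-O-TIPS retained)
Conditions: Pd(OAc)2 (10 mol %), PCy3·HBF4 (20 mol %), PivOH (30 mol %), Ag2CO3 (1.0 equiv), 4 Å MS, toluene (0.01 M), 110 °C
Reagents that add atoms: none
Why: Zerovalent palladium (formed in situ from Pd(OAc)2 and PCy3) inserts into the carbon–iodine bond at coumarin C8, Ag2CO3 removes iodide as AgI and brings in pivalate, pivalate-assisted concerted metalation–deprotonation cleaves the flavone C6–H bond, and reductive elimination from the diarylpalladium species forms the C6–C8 biaryl bond. The closest known reaction type is the silicon-tethered palladium-catalysed intramolecular C–H arylation of (2-halophenoxy)(aryloxy)di-tert-butylsilanes, which gives dibenzo-1,3,2-dioxasilepines as masked unsymmetrical 2,2'-biphenols. One ring is closed, the seven-membered dioxasilepine (flavone C6 and C5, O5, Si, coumarin O7, C7 and C8), by contraction of an eight-membered palladacycle at the reductive elimination, helped by the two tert-butyl groups, which narrow the O–Si–O angle (Thorpe–Ingold effect) and hold the two arenes face to face. No stereocentre is created, and the hindered axis is formed without control, as a racemate inside the bridge. Site selectivity is needed on both rings: the iodine fixes coumarin C8, and the bridge from O5 fixes flavone C6, because the other carbon ortho to O5 is the ring-fusion atom C4a, because flavone C8–H, C3–H and the ring B hydrogens cannot be reached across a one-atom bridge, and because C6–H, flanked by two oxygens, is the most acidic C–H of ring A. High dilution should hold back intermolecular arylation and Heck-type addition to the coumarin C3=C4 bond, and the non-polar, fluoride-free medium should spare all four aryl silyl ether bonds.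

**Step 5**
Reactants: 7 di-tert-butylsilylene-bridged 6-(coumarin-8-yl)flavone
Product: 8 6-(7-hydroxy-2-oxo-2H-chromen-8-yl)apigenin (target)
Conditions: Bu4NF (6 equiv), AcOH (6 equiv), THF, 0 °C → rt
Reagents that add atoms: none
Why: Fluoride-mediated cleavage of aryl silyl ethers, driven by the strength of the Si–F bond: all four Si–O(aryl) bonds (two TIPS ethers and both arms of the bridge) are broken in one operation, and the acetic acid buffer keeps the coumarin lactone closed while avoiding the hot mineral acid that could cause Wessely–Moser isomerisation of the 6-aryl to the 8-aryl flavone.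

**Compound list**
1 | apigenin, 5,7-dihydroxy-2-(4-hydroxyphenyl)-4H-chromen-4-one | O=c1cc(-c2ccc(O)cc2)oc2cc(O)cc(O)c12 | starting material
2 | 7,4'-bis-O-(triisopropylsilyl)apigenin, 5-OH free | O=c1cc(-c2ccc(O[Si](C(C)C)(C(C)C)C(C)C)cc2)oc2cc(O[Si](C(C)C)(C(C)C)C(C)C)cc(O)c12 | intermediate
3 | umbelliferone, 7-hydroxy-2H-chromen-2-one | O=c1ccc2ccc(O)cc2o1 | starting material
4 | 7-hydroxy-8-iodo-2H-chromen-2-one | O=c1ccc2ccc(O)c(I)c2o1 | intermediate
5 | di-tert-butyl[7,4'-bis-O-TIPS-apigenin-5-yloxy]silyl trifluoromethanesulfonate (not isolated) | O=c1cc(-c2ccc(O[Si](C(C)C)(C(C)C)C(C)C)cc2)oc2cc(O[Si](C(C)C)(C(C)C)C(C)C)cc(O[Si](OS(=O)(=O)C(F)(F)F)(C(C)(C)C)C(C)(C)C)c12 | intermediate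
6 | di-tert-butyl[7,4'-bis-O-TIPS-apigenin-5-yloxy](8-iodo-2-oxo-2H-chromen-7-yloxy)silane | O=c1cc(-c2ccc(O[Si](C(C)C)(C(C)C)C(C)C)cc2)oc2cc(O[Si](C(C)C)(C(C)C)C(C)C)cc(O[Si](Oc3ccc4ccc(=O)oc4c3I)(C(C)(C)C)C(C)(C)C)c12 | intermediate
7 | di-tert-butylsilylene-bridged biaryl, seven-membered 1,3,2-dioxasilepine fused to flavone ring A (C5–C6) and to the coumarin benzo ring (C7–C8), racemic axis | O=c1cc(-c2ccc(O[Si](C(C)C)(C(C)C)C(C)C)cc2)oc2cc(O[Si](C(C)C)(C(C)C)C(C)C)c3c(c12)O[Si](C(C)(C)C)(C(C)(C)C)Oc1ccc2ccc(=O)oc2c1-3 | intermediate
8 | 6-(7-hydroxy-2-oxo-2H-chromen-8-yl)apigenin | O=c1ccc2ccc(O)c(-c3c(O)cc4oc(-c5ccc(O)cc5)cc(=O)c4c3O)c2o1 | target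

**Step count**
Total step count: 5.
Longest linear sequence: 4 steps (1 → 2 → 6 → 7 → 8). The branch 3 → 4 joins at step 3.

**Steps most likely to fail**

Step 4.
- What may go wrong: palladation of the crowded C6–H bond, which lies between two silyloxy groups, may be slower than protodeiodination of the arylpalladium intermediate. It may also be slower than cleavage of the silicon bridge by pivalate and the water that is formed. Loss of a TIPS group alone would be harmless, since step 5 removes it anyway.
- Fallback: an untethered Suzuki–Miyaura cross-coupling of two prefunctionalised partners, which sets out from 2 and 4 and comes back at 8. Compound 2 is iodinated ortho to its free 5-OH with BnMe3NICl2 and CaCO3 in CH2Cl2–MeOH to the 6-iodoflavone F1. Compound 4 is silylated (TIPSCl, imidazole, DMF) to 8-iodo-7-(triisopropylsilyloxy)coumarin F2. Miyaura borylation of this iodide (B2pin2, PdCl2(dppf), KOAc, dioxane, 90 °C) gives the coumarin-8-yl pinacol boronate F3. Coupling of the two partners (Pd2(dba)3, SPhos, K3PO4, toluene, 100 °C) should give the tris-O-TIPS biaryl F4, which gives 8 under the conditions of step 5.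

Step 3.
- What may go wrong: the second substitution at the crowded silicon of 5 may be too slow, so that hydrolysis of 5 or redistribution to symmetrical bis(aryloxy)silanes takes over.
- Fallback: a carbon bridge made by O-alkylation instead of substitution at silicon, which sets out from 4, uses 2 as before and comes back at 8. Compound 4 is alkylated with ClCH2SCH3 (K2CO3, DMF) to the methylthiomethyl ether F5. SO2Cl2 in CH2Cl2 at 0 °C converts it into the aryl chloromethyl ether F6. This ether alkylates the 5-OH of 2 (iPr2NEt, CH2Cl2, reflux) to the mixed formaldehyde acetal F7. The conditions of step 4 should then close the seven-membered dibenzo-1,3-dioxepine F8. BCl3 (CH2Cl2, −78 → 0 °C), guided by chelation to the C4 carbonyl and O5, cleaves the acetal to the bis-O-TIPS triol F9, and the conditions of step 5 give 8.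

Step 5.
- What may go wrong: under basic fluoride the free phenoxides may suffer lactone opening and air oxidation, the buried bridge silicon may be cleaved slowly, and the very polar tetraphenol may be lost on isolation.
- Fallback: desilylative acetylation followed by release, which sets out from 7 and comes back at 8. CsF and Ac2O in MeCN convert each aryl silyl ether directly into an aryl acetate, so that no phenoxide accumulates. This gives the neutral, chromatographable tetraacetate F10. Acid-catalysed methanolysis (cat. HCl, MeOH, 40 °C) then gives 8.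

**Further compounds**
F1 | step 4 | 5-hydroxy-6-iodo-7-(triisopropylsilyloxy)-2-[4-(triisopropylsilyloxy)phenyl]-4H-chromen-4-one | O=c1cc(-c2ccc(O[Si](C(C)C)(C(C)C)C(C)C)cc2)oc2cc(O[Si](C(C)C)(C(C)C)C(C)C)c(I)c(O)c12
F2 | step 4 | 8-iodo-7-(triisopropylsilyloxy)-2H-chromen-2-one | O=c1ccc2ccc(O[Si](C(C)C)(C(C)C)C(C)C)c(I)c2o1
F3 | step 4 | 8-(4,4,5,5-tetramethyl-1,3,2-dioxaborolan-2-yl)-7-(triisopropylsilyloxy)-2H-chromen-2-one | O=c1ccc2ccc(O[Si](C(C)C)(C(C)C)C(C)C)c(B3OC(C)(C)C(C)(C)O3)c2o1
F4 | step 4 | target with flavone 7-O, 4'-O and coumarin 7-O as TIPS ethers, 5-OH free | O=c1ccc2ccc(O[Si](C(C)C)(C(C)C)C(C)C)c(-c3c(O[Si](C(C)C)(C(C)C)C(C)C)cc4oc(-c5ccc(O[Si](C(C)C)(C(C)C)C(C)C)cc5)cc(=O)c4c3O)c2o1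
F5 | step 3 | 8-iodo-7-[(methylsulfanyl)methoxy]-2H-chromen-2-one | CSCOc1ccc2ccc(=O)oc2c1I
F6 | step 3 | 7-(chloromethoxy)-8-iodo-2H-chromen-2-one | ClCOc1ccc2ccc(=O)oc2c1I
F7 | step 3 | mixed formaldehyde acetal of 2 (O5) and 4 (O7) | O=c1cc(-c2ccc(O[Si](C(C)C)(C(C)C)C(C)C)cc2)oc2cc(O[Si](C(C)C)(C(C)C)C(C)C)cc(OCOc3ccc4ccc(=O)oc4c3I)c12
F8 | step 3 | methylene-bridged biaryl, seven-membered 1,3-dioxepine analogue of 7 | O=c1cc(-c2ccc(O[Si](C(C)C)(C(C)C)C(C)C)cc2)oc2cc(O[Si](C(C)C)(C(C)C)C(C)C)c3c(c12)OCOc1ccc2ccc(=O)oc2c1-3
F9 | step 3 | target with flavone 7-O and 4'-O as TIPS ethers | O=c1ccc2ccc(O)c(-c3c(O[Si](C(C)C)(C(C)C)C(C)C)cc4oc(-c5ccc(O[Si](C(C)C)(C(C)C)C(C)C)cc5)cc(=O)c4c3O)c2o1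
F10 | step 5 | tetraacetate of the target | O=c1ccc2ccc(OC(C)=O)c(-c3c(OC(C)=O)cc4oc(-c5ccc(OC(C)=O)cc5)cc(=O)c4c3OC(C)=O)c2o1
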